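**Plan**

- Numbering is that of the tetralone; the hydroquinone ring is ring A. With the three phenols masked as methoxymethyl ethers, the cyclohexanone ring is cut at C3–C4 and at C1–C8a, leaving a diarylmethane and the three-carbon acyl unit C1–C3 as oxetan-2-one.
- Enabling feature: on ring A, C8a and C4a are neighbours, so a p-tolylsulfinyl group on C8a sits ortho to the doubly benzylic C4. It acidifies and chelates C4–Li, covers one face of C4, and is then exchanged for lithium at the carbon that must bond to C1.
- Forward: the naphthalene half (formylation, selective 4-O-demethylation, MOM ether) is joined through C4 to lithiated 2-bromo-1,4-bis(methoxymethoxy)benzene. Ionic hydrogenation gives the diarylmethane and an Andersen reaction puts the (S)-sulfinyl group on C8a.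
- Key event: a one-flask anionic (3+3) annulation. The C4 anion opens the β-lactone (C3–C4, strain release), sulfoxide–lithium exchange frees C8a–Li, and this closes the cyclohexanone ring on the carboxylate (C1–C8a). Both aromatic systems are carried through intact.
- Stereochemistry: the only stereocentre, C4 (S), comes from 1,4-induction by the sulfinyl sulfur, whose configuration comes from (−)-menthyl (S)-p-toluenesulfinate. Acid removes the three MOM groups at the end.

Key step: step 8

Assumption: the sense of 1,4-induction by the (S)-sulfinyl group on the diarylmethyl anion is taken from the lithium-chelate model (electrophile enters anti to the p-tolyl group); should the opposite sense be found, the (R)-sulfinate enantiomer of 11 is used with no other change.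

**Route**

Step 1
Reactants: 1 1,5-dimethoxynaphthalene
Product: 3 4,8-dimethoxynaphthalene-1-carbaldehyde, via iminium chloride 2 (not isolated)
Conditions: (chloromethylene)dimethyliminium chloride (1.3 equiv), ClCH2CH2Cl, 70 °C; then H2O, 50 °C
Reagents that add atoms: (chloromethylene)dimethyliminium chloride, C[N+](C)=CCl.[Cl-]; water, O
Why: Vilsmeier–Haack formylation of an electron-rich naphthalene should attack the α-position para to one methoxy group, and the symmetry of 1 makes the two such positions identical, so a single aldehyde is expected after hydrolysis of iminium salt 2.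

Step 2
Reactants: 3 4,8-dimethoxynaphthalene-1-carbaldehyde
Product: 4 4-hydroxy-8-methoxynaphthalene-1-carbaldehyde
Conditions: NaSEt (1.5 equiv), DMF, 110 °C; then aq HCl
Reagents that add atoms: none
Why: Thiolate O-demethylation (SN2 at methyl) should be selective for the 4-methoxy group, whose aryloxide is conjugated with the para formyl group, whereas the 8-methoxy group on the other ring has no such conjugation with C1.

Step 3
Reactants: 4 4-hydroxy-8-methoxynaphthalene-1-carbaldehyde
Product: 5 8-methoxy-4-(methoxymethoxy)naphthalene-1-carbaldehyde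
Conditions: NaH, ClCH2OCH3, DMF, 0 °C
Reagents that add atoms: chloromethyl methyl ether, COCCl
Why: Williamson-type O-alkylation of the naphthoxide gives a methoxymethyl ether that tolerates the organolithium steps and can be removed without touching the methyl ether that must survive.

Step 4
Reactants: 6 2-bromobenzene-1,4-diol
Product: 7 2-bromo-1,4-bis(methoxymethoxy)benzene
Conditions: NaH (2.2 equiv), ClCH2OCH3 (2.2 equiv), DMF, 0 °C to rt
Reagents that add atoms: chloromethyl methyl ether, COCCl
Why: Double Williamson-type O-alkylation gives the bis(methoxymethyl) ether, whose acetal oxygens later assist lithiation and stabilise the aryl metal species.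

Step 5
Reactants: 7 2-bromo-1,4-bis(methoxymethoxy)benzene; 5 8-methoxy-4-(methoxymethoxy)naphthalene-1-carbaldehyde
Product: 9 [2-bromo-3,6-bis(methoxymethoxy)phenyl][8-methoxy-4-(methoxymethoxy)naphthalen-1-yl]methanol (racemic), via aryllithium 8 (not isolated)
Conditions: LiN(i-Pr)2, THF, −78 °C; then 5, −78 °C; H2O
Reagents that add atoms: none
Why: Directed ortho-lithiation should occur at the ring C–H flanked by Br and OCH2OCH3 and the aryllithium adds 1,2 to the aldehyde; the carbinol centre forms as a racemate and is erased in step 6.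

Step 6
Reactants: 9 [2-bromo-3,6-bis(methoxymethoxy)phenyl][8-methoxy-4-(methoxymethoxy)naphthalen-1-yl]methanol
Product: 10 1-{[2-bromo-3,6-bis(methoxymethoxy)phenyl]methyl}-8-methoxy-4-(methoxymethoxy)naphthalene
Conditions: Et3SiH, CF3CO2H (2 equiv), CH2Cl2, −40 °C; aq NaHCO3
Reagents that add atoms: none
Why: Ionic hydrogenation should work because acid ionises the carbinol to a diarylmethyl cation strongly stabilised by the para-alkoxynaphthyl group and Et3SiH delivers hydride, which removes the carbinol stereocentre.

Step 7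
Reactants: 10 1-{[2-bromo-3,6-bis(methoxymethoxy)phenyl]methyl}-8-methoxy-4-(methoxymethoxy)naphthalene; 11 (1R,2S,5R)-menthyl (S)-4-methylbenzenesulfinate
Product: 13 8-methoxy-4-(methoxymethoxy)-1-({3,6-bis(methoxymethoxy)-2-[(S)-(4-methylphenyl)sulfinyl]phenyl}methyl)naphthalene, via Grignard reagent 12 (not isolated)
Conditions: Mg, LiCl, THF, 45 °C; then 11, THF/toluene, −30 to 0 °C; H2O
Reagents that add atoms: none
Why: In the Andersen sulfoxide synthesis the aryl Grignard reagent displaces menthoxide from sulfur with inversion, so the (S)-sulfinate should set the sulfur centre of 13 as (S).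

Step 8
Reactants: 13 8-methoxy-4-(methoxymethoxy)-1-({3,6-bis(methoxymethoxy)-2-[(S)-(4-methylphenyl)sulfinyl]phenyl}methyl)naphthalene; 14 oxetan-2-one
Product: 19 (4S)-5,8-bis(methoxymethoxy)-4-[8-methoxy-4-(methoxymethoxy)naphthalen-1-yl]-3,4-dihydronaphthalen-1(2H)-one, via benzylic lithium 15 (not isolated), via lithium carboxylate 16 (not isolated), via aryllithium 17 (not isolated), via gem-diolate 18 (not isolated)
Conditions: LiN(i-Pr)2 (1.1 equiv), THF, −78 °C; 14, −78 °C; t-BuLi (3.2 equiv), −78 to −30 °C; H2O
Reagents that add atoms: none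
Why: LiN(i-Pr)2 removes the doubly benzylic C4–H of 13 and the sulfinyl-chelated anion 15 opens oxetan-2-one at its CH2–O carbon (SN2 with release of four-membered-ring strain), which forms C3–C4 and lithium carboxylate 16; t-BuLi then attacks sulfur, the sulfoxide–lithium exchange frees aryllithium 17 at C8a, and 17 adds to the carboxylate carbon C1 to give gem-diolate 18, which collapses to ketone 19 on aqueous work-up. The closest known reaction types are the alkylation of ortho-sulfinyl benzylic carbanions with remote 1,4-induction, the alkyl–oxygen opening of β-lactones by soft carbanions, and the Parham cyclization of ortho-lithiated arylalkanoic acid salts. The cyclohexanone ring is closed by a 6-exo-trig addition of C8a–Li to the C1 carboxylate. The new stereocentre C4 is controlled by the (S)-sulfinyl group: lithium is held between the sulfinyl oxygen and C4, the p-tolyl group covers one face, and the lactone is delivered to the other, which should give (S)-C4. The step needs alkyl–oxygen instead of acyl attack on the lactone (secured by the soft, delocalised diarylmethyl anion), exchange at sulfur that expels the ring A aryllithium and not p-tolyllithium (secured by the flanking OCH2OCH3 group that stabilises C8a–Li), and ring closure faster than proton transfer from C4–H or C2–H (secured by the intramolecular six-membered geometry at low temperature).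

Step 9
Reactants: 19 (4S)-5,8-bis(methoxymethoxy)-4-[8-methoxy-4-(methoxymethoxy)naphthalen-1-yl]-3,4-dihydronaphthalen-1(2H)-one
Product: 20 (4S)-5,8-dihydroxy-4-(4-hydroxy-8-methoxynaphthalen-1-yl)-3,4-dihydronaphthalen-1(2H)-one
Conditions: HCl (aq, 3 M), MeOH, 45 °C
Reagents that add atoms: none
Why: Acid-catalysed acetal exchange (methanolysis) should remove the three methoxymethyl groups without touching the aryl methyl ether or the C4 centre, which has no pathway for epimerization under these conditions.

**Compound list**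

1 | 1,5-dimethoxynaphthalene | COc1cccc2c(OC)cccc12 | starting material
2 | N-[(4,8-dimethoxynaphthalen-1-yl)methylidene]-N-methylmethanaminium chloride | C[N+](C)=Cc1ccc(OC)c2cccc(OC)c12.[Cl-] | intermediate
3 | 4,8-dimethoxynaphthalene-1-carbaldehyde | O=Cc1ccc(OC)c2cccc(OC)c12 | intermediate
4 | 4-hydroxy-8-methoxynaphthalene-1-carbaldehyde | O=Cc1ccc(O)c2cccc(OC)c12 | intermediate
5 | 8-methoxy-4-(methoxymethoxy)naphthalene-1-carbaldehyde | O=Cc1ccc(OCOC)c2cccc(OC)c12 | intermediate
6 | 2-bromobenzene-1,4-diol (bromohydroquinone) | Oc1ccc(O)c(Br)c1 | starting material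
7 | 2-bromo-1,4-bis(methoxymethoxy)benzene | COCOc1ccc(OCOC)c(Br)c1 | intermediate
8 | [2-bromo-3,6-bis(methoxymethoxy)phenyl]lithium | COCOc1ccc(OCOC)c(Br)c1[Li] | intermediate
9 | [2-bromo-3,6-bis(methoxymethoxy)phenyl][8-methoxy-4-(methoxymethoxy)naphthalen-1-yl]methanol, racemic | COc1cccc2c(OCOC)ccc(C(O)c3c(OCOC)ccc(OCOC)c3Br)c12 | intermediate
10 | 1-{[2-bromo-3,6-bis(methoxymethoxy)phenyl]methyl}-8-methoxy-4-(methoxymethoxy)naphthalene | COc1cccc2c(OCOC)ccc(Cc3c(OCOC)ccc(OCOC)c3Br)c12 | intermediate
11 | (1R,2S,5R)-5-methyl-2-(propan-2-yl)cyclohexyl (S)-4-methylbenzenesulfinate, (−)-menthyl (S)-p-toluenesulfinate | C[C@@H]1CC[C@H]([C@@H](C1)O[S@](=O)c2ccc(C)cc2)C(C)C | starting material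
12 | bromo{3,6-bis(methoxymethoxy)-2-{[8-methoxy-4-(methoxymethoxy)naphthalen-1-yl]methyl}phenyl}magnesium | COc1cccc2c(OCOC)ccc(Cc3c(OCOC)ccc(OCOC)c3[Mg]Br)c12 | intermediate
13 | 8-methoxy-4-(methoxymethoxy)-1-({3,6-bis(methoxymethoxy)-2-[(S)-(4-methylphenyl)sulfinyl]phenyl}methyl)naphthalene | COc1cccc2c(OCOC)ccc(Cc3c(OCOC)ccc(OCOC)c3[S@@](=O)c4ccc(C)cc4)c12 | intermediate
14 | oxetan-2-one (β-propiolactone) | O=C1CCO1 | starting material
15 | benzylic lithium derivative of 13 (lithium on the diarylmethyl carbon, sulfur (S)) | COc1cccc2c(OCOC)ccc(C([Li])c3c(OCOC)ccc(OCOC)c3[S@@](=O)c4ccc(C)cc4)c12 | intermediate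
16 | lithium (4S)-4-{3,6-bis(methoxymethoxy)-2-[(S)-(4-methylphenyl)sulfinyl]phenyl}-4-[8-methoxy-4-(methoxymethoxy)naphthalen-1-yl]butanoate | COc1cccc2c(OCOC)ccc([C@H](CCC(=O)O[Li])c3c(OCOC)ccc(OCOC)c3[S@@](=O)c4ccc(C)cc4)c12 | intermediate
17 | lithium (4S)-4-[2-lithio-3,6-bis(methoxymethoxy)phenyl]-4-[8-methoxy-4-(methoxymethoxy)naphthalen-1-yl]butanoate | COc1cccc2c(OCOC)ccc([C@H](CCC(=O)O[Li])c3c(OCOC)ccc(OCOC)c3[Li])c12 | intermediate
18 | dilithium (4S)-5,8-bis(methoxymethoxy)-4-[8-methoxy-4-(methoxymethoxy)naphthalen-1-yl]-1,2,3,4-tetrahydronaphthalene-1,1-diolate | COc1cccc2c(OCOC)ccc([C@@H]3CCC(O[Li])(O[Li])c4c(OCOC)ccc(OCOC)c43)c12 | intermediate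
19 | (4S)-5,8-bis(methoxymethoxy)-4-[8-methoxy-4-(methoxymethoxy)naphthalen-1-yl]-3,4-dihydronaphthalen-1(2H)-one | COc1cccc2c(OCOC)ccc([C@@H]3CCC(=O)c4c(OCOC)ccc(OCOC)c43)c12 | intermediate
20 | (4S)-5,8-dihydroxy-4-(4-hydroxy-8-methoxynaphthalen-1-yl)-3,4-dihydronaphthalen-1(2H)-one | COc1cccc2c(O)ccc([C@@H]3CCC(=O)c4c(O)ccc(O)c43)c12 | target

**Count and risks**

Total steps: 9. Longest linear sequence: 8 steps (steps 1, 2, 3, 5, 6, 7, 8, 9).

Steps most likely to fail:

1. Step 8. What may go wrong: attack of anion 15 at the acyl carbon of the lactone instead of the CH2–O carbon, weak facial discrimination at C4, and quenching of aryllithium 17 by proton transfer before ring closure. Fallback (no auxiliary, resolution at the end): it sets out from 10. LiN(i-Pr)2 gives the benzylic lithium F1, which is alkylated by oxetan-2-one 14 and acidified to the racemic 4,4-diarylbutanoic acid F2. n-BuLi (2.2 equiv) forms, by bromine–lithium exchange, the lithium ortho-lithioarylbutanoate F3, whose Parham cyclization gives the racemic protected tetralone F4. Chromatography on a chiral stationary phase separates 19 from its (R)-enantiomer F5, and the route is rejoined at 19.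

2. Step 2. What may go wrong: loss of site selectivity in the thiolate demethylation (cleavage of the 8-methyl ether or of both ethers). Fallback (the two oxygens are told apart before the carbon substituent is introduced): it sets out from 1. One of the two equivalent methyl ethers is cleaved with NaSEt (1 equiv) to give 5-methoxynaphthalen-1-ol F6. N-Bromosuccinimide in acetonitrile should brominate para to the free hydroxyl to give 4-bromo-5-methoxynaphthalen-1-ol F7. NaH/ClCH2OCH3 gives 1-bromo-8-methoxy-4-(methoxymethoxy)naphthalene F8, n-BuLi gives the naphthyllithium F9, and formylation with DMF rejoins the route at 5.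

3. Step 7. What may go wrong: slow magnesium insertion into the hindered, electron-rich bromide 10, and erosion of the sulfur configuration through a second attack of the Grignard reagent on the product sulfoxide. Fallback (sulfur installed before the diarylmethane is assembled): it sets out from 7. Magnesium insertion gives the unhindered Grignard reagent F10, whose Andersen reaction with 11 gives (S)-2,5-bis(methoxymethoxy)phenyl 4-methylphenyl sulfoxide F11. LiN(i-Pr)2 lithiates between the sulfinyl and OCH2OCH3 groups to give the ortho-lithio sulfoxide F12, which adds to aldehyde 5 to give the carbinol F13 as a mixture of carbinol epimers. Ionic hydrogenation with Et3SiH/CF3CO2H then rejoins the route at 13.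

Further compounds
F1 | step 8 | benzylic lithium derivative of 10 | COc1cccc2c(OCOC)ccc(C([Li])c3c(OCOC)ccc(OCOC)c3Br)c12
F2 | step 8 | 4-[2-bromo-3,6-bis(methoxymethoxy)phenyl]-4-[8-methoxy-4-(methoxymethoxy)naphthalen-1-yl]butanoic acid, racemic | COc1cccc2c(OCOC)ccc(C(CCC(=O)O)c3c(OCOC)ccc(OCOC)c3Br)c12
F3 | step 8 | lithium 4-[2-lithio-3,6-bis(methoxymethoxy)phenyl]-4-[8-methoxy-4-(methoxymethoxy)naphthalen-1-yl]butanoate, racemic | COc1cccc2c(OCOC)ccc(C(CCC(=O)O[Li])c3c(OCOC)ccc(OCOC)c3[Li])c12
F4 | step 8 | 5,8-bis(methoxymethoxy)-4-[8-methoxy-4-(methoxymethoxy)naphthalen-1-yl]-3,4-dihydronaphthalen-1(2H)-one, racemic | COc1cccc2c(OCOC)ccc(C3CCC(=O)c4c(OCOC)ccc(OCOC)c43)c12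
F5 | step 8 | (4R)-5,8-bis(methoxymethoxy)-4-[8-methoxy-4-(methoxymethoxy)naphthalen-1-yl]-3,4-dihydronaphthalen-1(2H)-one | COc1cccc2c(OCOC)ccc([C@H]3CCC(=O)c4c(OCOC)ccc(OCOC)c43)c12
F6 | step 2 | 5-methoxynaphthalen-1-ol | COc1cccc2c(O)cccc12
F7 | step 2 | 4-bromo-5-methoxynaphthalen-1-ol | COc1cccc2c(O)ccc(Br)c12
F8 | step 2 | 1-bromo-8-methoxy-4-(methoxymethoxy)naphthalene | COc1cccc2c(OCOC)ccc(Br)c12
F9 | step 2 | [8-methoxy-4-(methoxymethoxy)naphthalen-1-yl]lithium | COc1cccc2c(OCOC)ccc([Li])c12
F10 | step 7 | bromo[2,5-bis(methoxymethoxy)phenyl]magnesium | COCOc1ccc(OCOC)c([Mg]Br)c1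
F11 | step 7 | (S)-2,5-bis(methoxymethoxy)phenyl 4-methylphenyl sulfoxide | COCOc1ccc(OCOC)c([S@@](=O)c2ccc(C)cc2)c1
F12 | step 7 | {3,6-bis(methoxymethoxy)-2-[(S)-(4-methylphenyl)sulfinyl]phenyl}lithium | COCOc1ccc(OCOC)c([S@@](=O)c2ccc(C)cc2)c1[Li]
F13 | step 7 | {3,6-bis(methoxymethoxy)-2-[(S)-(4-methylphenyl)sulfinyl]phenyl}[8-methoxy-4-(methoxymethoxy)naphthalen-1-yl]methanol, mixture of carbinol epimers | COc1cccc2c(OCOC)ccc(C(O)c3c(OCOC)ccc(OCOC)c3[S@@](=O)c4ccc(C)cc4)c12
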